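**Plan**

- The retrosynthesis cuts (a) the bond between the quinone ring and side-chain C1 (decarboxylative radical alkylation), (b) C7–C8 (Li2CuCl4-catalysed alkyl–alkyl coupling) and (c) the four bonds C16–C15, C14–C13, C12–C11 and C10–C9 in one operation. The side chain is numbered C1 at the ring to C17.
- Cut (c) is possible because C8–C17, with methyl groups on C9, C11, C13 and C15, is an ethyl group (C16–C17) followed by four head-to-tail propene units, i.e. a four-unit piece of isotactic polypropylene.
- Forward: four molecules of propene are joined on each ethyl group of diethylzinc and the chain is capped with iodine at C8; C1–C7 are added as a nonenyl Grignard reagent; the alkene is cut to the C22 acid; the acid is joined to the quinone with loss of CO2.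
- No ring is closed anywhere: the only ring, the benzoquinone, is obtained by oxidation of an aniline.
- All four stereocentres come from the oligomerisation, by enantiomorphic site control of a C2-symmetric ansa-zirconocene; no later step touches a stereocentre.

Key step: step 1

Assumption: the enantiomer of the ansa-zirconocene that selects the re face of propene is the one used; the sense of induction is to be established on the first run.

Assumption: the precatalyst [C2H4(4,5,6,7-tetrahydro-1-indenyl)2]ZrMe2 contributes no atoms and is treated as a stock catalyst, obtainable from the commercial racemic dichloride by binaphtholate resolution and methylation with MeLi.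

**Step 1**
Reactants: 1 propene (the first of the four molecules that each chain takes up); 2 diethylzinc
Product: 4 (2S,4S,6S,8S)-1-iodo-2,4,6,8-tetramethyldecane, via bis[(2S,4S,6S,8S)-2,4,6,8-tetramethyldecyl]zinc 3 (not isolated)
Conditions: C2-symmetric [C2H4(4,5,6,7-tetrahydro-1-indenyl)2]ZrMe2 (0.1 mol% per Zn–C; one enantiomer, of the sense that gives 4), [Ph3C][B(C6F5)4] (1 equiv per Zr), toluene, −20 °C, propene fed slowly to 8 equiv per Zn (4 per Zn–C bond); then I2 (2 equiv per Zn), THF, −20 °C to rt; fractional distillation under reduced pressure
Reagents that add atoms: propene for the second insertion, CC=C; propene for the third insertion, CC=C; propene for the fourth insertion, CC=C; iodine, II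
Why: Proposed new method: each ethyl group of 2 passes reversibly from zinc to the cationic tetravalent zirconium centre and there takes up four molecules of propene (eight per zinc) by successive 1,2-migratory insertions, so that C16–C15, C14–C13, C12–C11 and C10–C9 form in turn, before the chain returns to zinc as 3 and I2 converts each Zn–C8 bond into C8–I (overall 8 C3H6 + ZnEt2 + 2 I2 gives two molecules of 4 and ZnI2). The closest known reaction types are coordinative chain-transfer polymerisation of propene on ZnEt2 with isospecific ansa-zirconocenes and zirconium-catalysed asymmetric carboalumination of 1-alkenes; new is the use of a single-enantiomer catalyst to stop at a tetramer of defined absolute configuration. No ring closes. Each of the four stereocentres (C9, C11, C13, C15) is set by enantiomorphic site control: the ligand framework of the chosen enantiomer orients the growing chain, which in turn admits only the re face of propene at either of the two homotopic sites, so the same face is taken four times and the all-syn, all-S array of 4 results independently of the chain end. The step needs 1,2-regiochemistry (secured by the methyl group of propene, which keeps the metal on the CH2 terminus), uniform face selection (secured by the C2-symmetric site at −20 °C) and a narrow chain-length distribution (secured by Zn/Zr exchange that is fast relative to insertion under starved propene feed, which should give a Poisson distribution centred on four insertions, and by distillation of the C14 iodide from its C11 and C17 homologues). The least secure event is the first insertion into the Zr–ethyl bond, whose β-carbon is only a methyl group and steers the incoming propene less firmly than the branched chain does later.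

**Step 2**
Reactants: 4 (2S,4S,6S,8S)-1-iodo-2,4,6,8-tetramethyldecane; 5 9-bromonon-1-ene
Product: 7 (11R,13R,15S,17S)-11,13,15,17-tetramethylnonadec-1-ene, via non-8-enylmagnesium bromide 6 (not isolated)
Conditions: 5, Mg, THF, rt to 40 °C; then 4 (6 in 1.5-fold excess), Li2CuCl4 (3 mol%), THF/NMP, −10 °C to rt
Reagents that add atoms: magnesium (held in intermediate 6 and lost again before 7), [Mg]
Why: Li2CuCl4-catalysed cross-coupling of a primary alkyl iodide with a primary alkyl Grignard reagent (NMP as promoter) is routine for β-methyl-branched electrophiles in branched-lipid synthesis, forms the C7–C8 bond without touching the terminal alkene, and involves no stereocentre because the reacting carbon is the CH2 of 4.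

**Step 3**
Reactants: 7 (11R,13R,15S,17S)-11,13,15,17-tetramethylnonadec-1-ene
Product: 8 (10R,12R,14S,16S)-10,12,14,16-tetramethyloctadecanoic acid
Conditions: RuCl3 (2 mol%), NaIO4 (4.1 equiv), MeCN/EtOAc/H2O, rt
Reagents that add atoms: sodium periodate, [Na+].[O-]I(=O)(=O)=O; water, O
Why: Oxidative cleavage of a terminal alkene by RuO4 (formed catalytically from RuCl3 and NaIO4) gives the carboxylic acid one carbon shorter in a two-phase medium that suits a lipophilic substrate, and alkene cleavage is far faster than attack on the tertiary C–H bonds of a methyl-branched chain, so the four stereocentres persist.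

**Step 4**
Reactants: 9 2-methoxy-5-methylaniline
Product: 10 2-methoxy-5-methyl-1,4-benzoquinone
Conditions: Na2Cr2O7, aq. H2SO4, 0–10 °C; extraction with CH2Cl2
Reagents that add atoms: water for the oxygen para to nitrogen, O; water for the oxygen that replaces nitrogen, O
Why: Oxidation of a primary aniline with a free para position by Na2Cr2O7 in aqueous H2SO4 is the classical route to p-benzoquinones (oxidation to the quinone imine, then hydrolysis in the acidic medium), and it places the methoxy and methyl groups 2,5 to one another as required.

**Step 5**
Reactants: 8 (10R,12R,14S,16S)-10,12,14,16-tetramethyloctadecanoic acid; 10 2-methoxy-5-methyl-1,4-benzoquinone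
Product: 11 5-methoxy-2-methyl-3-[(9R,11R,13S,15S)-9,11,13,15-tetramethylheptadecyl]cyclohexa-2,5-diene-1,4-dione
Conditions: 10 (2 equiv), AgNO3 (0.3 equiv), (NH4)2S2O8 (1.5 equiv, slow addition), MeCN/H2O, 70 °C
Reagents that add atoms: none
Why: In this Minisci-type (Jacobsen–Torssell) alkylation, oxidative decarboxylation by AgNO3 and persulfate gives the primary alkyl radical, which adds to the quinone and is re-oxidised; the nucleophilic radical should attack C6 of 10, the free CH next to the methyl-bearing carbon, rather than C3 of the electron-rich methoxy enol ether, as in the alkylation of 2,3-dimethoxy-5-methylbenzoquinone, and the nearest stereocentre lies eight bonds from the radical carbon.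

**Compound list**

1 | propene | CC=C | starting material
2 | diethylzinc | CC[Zn]CC | starting material
3 | bis[(2S,4S,6S,8S)-2,4,6,8-tetramethyldecyl]zinc | CC[C@H](C)C[C@H](C)C[C@H](C)C[C@H](C)C[Zn]C[C@@H](C)C[C@@H](C)C[C@@H](C)C[C@@H](C)CC | intermediate
4 | (2S,4S,6S,8S)-1-iodo-2,4,6,8-tetramethyldecane | CC[C@H](C)C[C@H](C)C[C@H](C)C[C@H](C)CI | intermediate
5 | 9-bromonon-1-ene | C=CCCCCCCCBr | starting material
6 | non-8-enylmagnesium bromide | C=CCCCCCCC[Mg]Br | intermediate
7 | (11R,13R,15S,17S)-11,13,15,17-tetramethylnonadec-1-ene | CC[C@H](C)C[C@H](C)C[C@H](C)C[C@H](C)CCCCCCCCC=C | intermediate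
8 | (10R,12R,14S,16S)-10,12,14,16-tetramethyloctadecanoic acid | CC[C@H](C)C[C@H](C)C[C@H](C)C[C@H](C)CCCCCCCCC(=O)O | intermediate
9 | 2-methoxy-5-methylaniline | COc1ccc(C)cc1N | starting material
10 | 2-methoxy-5-methyl-1,4-benzoquinone | COC1=CC(=O)C(C)=CC1=O | intermediate
11 | 5-methoxy-2-methyl-3-[(9R,11R,13S,15S)-9,11,13,15-tetramethylheptadecyl]cyclohexa-2,5-diene-1,4-dione (CNP0330767.1) | CC[C@H](C)C[C@H](C)C[C@H](C)C[C@H](C)CCCCCCCCC1=C(C)C(=O)C=C(OC)C1=O | target

**Step count**

Total: 5 steps. Longest linear sequence: 4 steps (steps 1, 2, 3, 5); step 4 is a one-step branch.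

**Steps most likely to fail**

Step 1 (proposed new method). Three processes may go wrong.
- Chain exchange between zinc and zirconium may be slow relative to insertion, which would broaden the chain-length distribution until the tetramer can no longer be distilled out in useful amount; compound 3 is in any case only the tetramer member of a statistical family of dialkylzincs.
- Face selection at the first insertion into the Zr–ethyl bond may be eroded, leaving the C15 epimer, which would co-distil and has to be assayed by 13C NMR on 4.
- Occasional 2,1-insertion or β-hydride elimination would divert chains.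

Fallback (known chemistry, iterative zirconium-catalysed asymmetric carboalumination with vinylation): step 1 draws only on feedstocks, so this fallback takes commercial (S)-1-bromo-2-methylbutane (CC[C@H](C)CBr) in place of propene 1 and diethylzinc 2 and comes back to the route at iodide 4. The bromide is converted with Mg in THF into (S)-2-methylbutylmagnesium bromide F1, which Kumada coupling with vinyl bromide (Pd(PPh3)4, THF) turns into (S)-4-methylhex-1-ene F2; the C15 centre is thus taken from the chiral pool. Three rounds of asymmetric methylalumination (Me3Al, the enantiomer of (NMI)2ZrCl2 that delivers the (S)-2-methylalkyl metal, expected to be the (+)-form, NMI = 1-neomenthylindenyl, methylaluminoxane (MeAlO)n, CH2Cl2) then add one CH2–CH(CH3) unit each under catalyst control. F2 gives dimethyl[(2S,4S)-2,4-dimethylhexyl]alane F3, whose vinylation in the same pot (Zn(OTf)2, DMF, vinyl bromide, Pd(DPEphos)Cl2) gives (4R,6S)-4,6-dimethyloct-1-ene F4. F4 gives dimethyl[(2S,4S,6S)-2,4,6-trimethyloctyl]alane F5 and, after the same vinylation, (4R,6S,8S)-4,6,8-trimethyldec-1-ene F6. F6 gives dimethyl[(2S,4S,6S,8S)-2,4,6,8-tetramethyldecyl]alane F7, which I2 in THF cleaves to iodide 4. Diastereomeric purity is checked at F4 and F6.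

Step 5. The waxy acid may stay out of the aqueous acetonitrile phase, so that its radical forms slowly and is lost to oxidation or dimerisation. A second alkylation, or competing attack at C3 next to the methoxy group, may erode the yield of the wanted regioisomer.

Fallback (regiochemistry fixed by an aromatic Claisen rearrangement): it sets out from iodide 4 and comes back at target 11. Iodide 4 is coupled (Li2CuCl4, THF/NMP) with hex-5-enylmagnesium bromide F8, made from 6-bromohex-1-ene and Mg, to give (8R,10R,12S,14S)-8,10,12,14-tetramethylhexadec-1-ene F9. Commercial 2-methoxy-5-methylphenol is O-allylated (allyl bromide, K2CO3, acetone) to 2-(allyloxy)-1-methoxy-4-methylbenzene F10. On heating (N,N-diethylaniline, 200 °C) this rearranges to 2-allyl-6-methoxy-3-methylphenol F11, because the only free ortho position lies between the oxygen-bearing and the methyl-bearing carbon. Cross-metathesis of F9 with an excess of F11 (second-generation Grubbs catalyst, CH2Cl2, 40 °C) should give mainly 6-methoxy-3-methyl-2-[(2E,9R,11R,13S,15S)-9,11,13,15-tetramethylheptadec-2-en-1-yl]phenol F12. Hydrogenation (H2, Pd/C, EtOAc) gives 6-methoxy-3-methyl-2-[(9R,11R,13S,15S)-9,11,13,15-tetramethylheptadecyl]phenol F13, and oxidation at the free para position (Co(salen), O2, DMF) gives target 11.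

Step 2. Substitution at the β-branched primary carbon may be slow, so that iodine–magnesium exchange, reduction and homocoupling of the Grignard reagent consume the iodide.

Fallback (polarity reversed, acid function carried in): it sets out from iodide 4 and comes back at acid 8, which makes step 3 unnecessary. Iodide 4 is converted with Mg in THF into (2S,4S,6S,8S)-2,4,6,8-tetramethyldecylmagnesium iodide F14. Commercial 8-bromooctanoic acid is deprotonated with t-BuMgCl to chloromagnesium 8-bromooctanoate F15. The two are joined with Li2CuCl4 (cat.) in THF at −20 °C, and acidic work-up gives acid 8.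

**Further compounds**

F1 | step 1 | (S)-2-methylbutylmagnesium bromide | CC[C@H](C)C[Mg]Br
F2 | step 1 | (S)-4-methylhex-1-ene | CC[C@H](C)CC=C
F3 | step 1 | dimethyl[(2S,4S)-2,4-dimethylhexyl]alane | CC[C@H](C)C[C@H](C)C[Al](C)C
F4 | step 1 | (4R,6S)-4,6-dimethyloct-1-ene | CC[C@H](C)C[C@H](C)CC=C
F5 | step 1 | dimethyl[(2S,4S,6S)-2,4,6-trimethyloctyl]alane | CC[C@H](C)C[C@H](C)C[C@H](C)C[Al](C)C
F6 | step 1 | (4R,6S,8S)-4,6,8-trimethyldec-1-ene | CC[C@H](C)C[C@H](C)C[C@H](C)CC=C
F7 | step 1 | dimethyl[(2S,4S,6S,8S)-2,4,6,8-tetramethyldecyl]alane | CC[C@H](C)C[C@H](C)C[C@H](C)C[C@H](C)C[Al](C)C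
F8 | step 5 | hex-5-enylmagnesium bromide | C=CCCCC[Mg]Br
F9 | step 5 | (8R,10R,12S,14S)-8,10,12,14-tetramethylhexadec-1-ene | CC[C@H](C)C[C@H](C)C[C@H](C)C[C@H](C)CCCCCC=C
F10 | step 5 | 2-(allyloxy)-1-methoxy-4-methylbenzene | COc1ccc(C)cc1OCC=C
F11 | step 5 | 2-allyl-6-methoxy-3-methylphenol | COc1ccc(C)c(CC=C)c1O
F12 | step 5 | 6-methoxy-3-methyl-2-[(2E,9R,11R,13S,15S)-9,11,13,15-tetramethylheptadec-2-en-1-yl]phenol | CC[C@H](C)C[C@H](C)C[C@H](C)C[C@H](C)CCCCC/C=C/Cc1c(C)ccc(OC)c1O
F13 | step 5 | 6-methoxy-3-methyl-2-[(9R,11R,13S,15S)-9,11,13,15-tetramethylheptadecyl]phenol | CC[C@H](C)C[C@H](C)C[C@H](C)C[C@H](C)CCCCCCCCc1c(C)ccc(OC)c1O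
F14 | step 2 | (2S,4S,6S,8S)-2,4,6,8-tetramethyldecylmagnesium iodide | CC[C@H](C)C[C@H](C)C[C@H](C)C[C@H](C)C[Mg]I
F15 | step 2 | chloromagnesium 8-bromooctanoate | BrCCCCCCCC(=O)O[Mg]Cl
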